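**Plateau first.** From 10.0 h on, watch the substrate in oak and maple: it holds still while product climbs. Take the two last readings, at 15.0 h, as the fraction left: 43.0% of the charge, with a scatter of 1.1 percentage points.

| flask | substrate | partner | scavenger | remark | time |
|---|---|---|---|---|---|
| oak | 0.10 M | 0.50 M | 0.11 M | run made earlier |  |
| maple | 0.10 M | 0.50 M | 0.12 M | run made earlier |  |
| north-west | 0.10 M | 0.500 M | 0.100 M |  | 30 h |
| north-east | 0.10 M | 0.500 M | 0.130 M |  | 30 h |
| south-east | 0.10 M | 0.500 M | 0.170 M |  | 30 h |

| run | time / h | substrate / % | product / % |
|---|---|---|---|
| oak | 3.00 | 53 | 7 |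
| oak | 6.00 | 46 | 15 |
| oak | 10.0 | 43 | 27 |
| oak | 12.0 | 42 | 32 |
| oak | 15.0 | 43 | 35 |
| maple | 3.00 | 55 | 5 |
| maple | 6.00 | 45 | 18 |
| maple | 10.0 | 44 | 27 |
| maple | 12.0 | 43 | 31 |
| maple | 15.0 | 43 | 34 |

(standard deviation of a reading: 1.5 percentage points)

1. part of the substrate that has reacted at the end, north-west
2. part of the substrate that has reacted at the end, north-east
3. part of the substrate that has reacted at the end, south-east
4. what raising the concentration of scavenger from its lowest to its highest value here does to the part of the substrate that has reacted (changes below 5 percentage points count as none) (it falls / no change / it rises)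



**Stop reckoning.** Assume that the partner decays first-order on its own and captures substrate in a pseudo-first-order step. Divide the capture rate by the partner's loss rate. Time drops out, and the logarithm of substrate charged over substrate left equals a constant times the partner charge. That pair of readings makes the constant 1.69 L mol⁻¹.

**Weak link.** Two readings carry the plateau, so use all those from 10.0 h on. That gives 43.0% left, with a scatter of 0.61 points. The selectivity factor S, the logarithm of charged over left substrate per unit of partner charged, becomes 1.69 L mol⁻¹. Oak gives 1.70 L mol⁻¹ and maple 1.67 L mol⁻¹, and S holds no scavenger term. With the partner charge unchanged at 0.500 M, I reckon 57.0% reacted in north-west, north-east and south-east. South-east, at 0.170 M, lies beyond the 0.12 M of maple.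

**The forecast.** It gives 57%, 57% and 57%, and no change: “the first step has simply stopped, perhaps because an agent died or something was used up”.

**The flask.** It gives 57.1%, 57.3% and 57.4%; the change across the scavenger range is 0.26 points, so no change.

    intermediate ⇌ product + released group (K = 0.200 M, k = 0.0815 h⁻¹)
    scavenger + released group → scavenged by-product (k = 18.7 L mol⁻¹ h⁻¹)
    partner + released group ⇌ idle adduct, settled at all times (K = 76.2 L mol⁻¹)
    partner → decomposed reagent (k = 0.0855 h⁻¹)
    substrate + partner ⇌ intermediate (K = 4.00 L mol⁻¹, k = 0.644 L mol⁻¹ h⁻¹)

**Partner test.** North-west returns S = 1.69 L mol⁻¹, with 7.5% of its partner charge left at 30.0 h. To make the forecast wrong, move a charge: with the other amounts and the time held, south-east shifts by 5 points at 0.422 M or 0.596 M of partner, or at 0.238 M of substrate. Charge 1.2 M of partner to the north-west recipe, and S gives 86.8% reacted. That neighbouring flask gives 78.5%, with 21.5% of its substrate left and 7.93% held as intermediate.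

All runs are simulated with made-up constants.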